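**Plan**

- Retrosynthesis: the free acid of ring B is first masked as a tert-butyl ester. Ring A (C1 ester carbon, C2 heptyl, C4 methoxy, C6 hydroxyl) is then cut at C2–C3 and C1–C6, because this pattern is what a 1,3-dioxygenated silyloxydiene leaves when it adds across a dec-2-ynoate.
- The remaining cuts are the aryl ynoate C–O bond, the C4–O bond of ring B (C–H borylation/oxidation) and the benzylic C–C bond of the pentyl chain (lateral alkylation of a toluate).
- Forward: ring B is bought as an arene and elaborated (tert-butyl ester, butylation of the methyl group, C4 hydroxylation), then acylated with decynoic acid. Ring A is built last on the alkyne by cycloaddition and aromatisation, and acidolysis frees the acid.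
- Stereochemistry: the target has no stereocentre and no defined double bond, so nothing has to be set. The one transient stereocentre (ketal carbon of the cycloadduct) is racemic and disappears on aromatisation.

Key step: step 6

Remark: 2-methoxy-6-methylbenzoic acid, 1-iodobutane, dec-2-ynoic acid and methyl (E)-3-methoxybut-2-enoate are taken as commercial, and LDA is used as a commercial solution.
Remark: species formed as a discrete stage in the flask (lithio species, boronate, cycloadduct, silyl ether) are numbered as non-isolated intermediates. The ketene-acetal geometry of the diene is left undefined because both isomers lead to the same arene.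

**Route**

Step 1
Reactants: 1 2-methoxy-6-methylbenzoic acid
Product: 2 tert-butyl 2-methoxy-6-methylbenzoate
Conditions: tert-butyl 2,2,2-trichloroacetimidate (2 equiv), BF3·OEt2 (cat.), CH2Cl2–cyclohexane, rt
Reagents that add atoms: tert-butyl 2,2,2-trichloroacetimidate, CC(C)(C)OC(=N)C(Cl)(Cl)Cl
Why: Acid-catalysed O-alkylation of the carboxylic acid by the trichloroacetimidate (tert-butyl cation transfer) forms the ester at oxygen, so the di-ortho-substituted carbonyl carbon never has to be attacked.

Step 2
Reactants: 2 tert-butyl 2-methoxy-6-methylbenzoate; 3 1-iodobutane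
Product: 5 tert-butyl 2-methoxy-6-pentylbenzoate, via benzylic lithium species 4 (not isolated)
Conditions: LDA (1.1 equiv), THF, −78 °C; then 3 (1.3 equiv), DMPU, −78 → −20 °C
Reagents that add atoms: none
Why: Lateral lithiation of the ortho-toluate by LDA should give an ester-stabilised benzylic anion that is C-alkylated by the primary iodide (SN2), the bulky tert-butyl ester suppressing self-condensation.

Step 3
Reactants: 5 tert-butyl 2-methoxy-6-pentylbenzoate
Product: 7 tert-butyl 4-hydroxy-2-methoxy-6-pentylbenzoate, via aryl pinacol boronate 6 (not isolated)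
Conditions: [Ir(OMe)(cod)]2 (1.5 mol %), dtbpy (3 mol %), B2pin2 (0.7 equiv), THF, 80 °C; evaporate; then Oxone, acetone–H2O, rt, short contact
Reagents that add atoms: potassium peroxymonosulfate (active component of Oxone), [K+].[O-]S(=O)(=O)OO
Why: Iridium-catalysed C–H borylation is sterically governed and should select C4, the only ring C–H without an ortho substituent, and the boronate is then oxidised to the phenol in the same flask (one-pot borylation–oxidation).

Step 4
Reactants: 7 tert-butyl 4-hydroxy-2-methoxy-6-pentylbenzoate; 8 dec-2-ynoic acid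
Product: 9 tert-butyl 4-(dec-2-ynoyloxy)-2-methoxy-6-pentylbenzoate
Conditions: DCC (1.25 equiv), DMAP (5 mol %), CH2Cl2, 0 °C → rt
Reagents that add atoms: none
Why: Steglich esterification (carbodiimide activation with catalytic DMAP) should acylate the unhindered C4 phenol, low temperature and little DMAP being chosen to keep the ynoate from isomerising to the allenoate.

Step 5
Reactants: 10 methyl (E)-3-methoxybut-2-enoate
Product: 12 1,3-dimethoxy-1-(trimethylsilyloxy)buta-1,3-diene, via lithium dienolate 11 (not isolated)
Conditions: LDA (1.1 equiv), THF, −78 °C; then TMSCl (1.3 equiv), −78 °C → rt; pentane, filter under Ar, bulb-to-bulb distillation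
Reagents that add atoms: chlorotrimethylsilane, C[Si](C)(C)Cl
Why: Kinetic γ-deprotonation of the β-methoxy enoate gives the extended lithium dienolate, which silicon traps at oxygen (silyl ketene acetal formation) to give the Brassard-type diene, used freshly distilled.

Step 6
Reactants: 9 tert-butyl 4-(dec-2-ynoyloxy)-2-methoxy-6-pentylbenzoate; 12 1,3-dimethoxy-1-(trimethylsilyloxy)buta-1,3-diene
Product: 15 tert-butyl 4-[(2-heptyl-6-hydroxy-4-methoxybenzoyl)oxy]-2-methoxy-6-pentylbenzoate, via cyclohexadiene cycloadduct 13 (not isolated), via aryl trimethylsilyl ether 14 (not isolated)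
Conditions: 12 (3 equiv), PhMe, 110–120 °C, sealed tube, Ar; then 0.5 M HCl, THF, 0 °C
Reagents that add atoms: none
Why: The electron-rich diene 12 and the electron-poor ynoate 9 should combine in a normal-electron-demand Diels–Alder reaction (concerted but asynchronous, or Mukaiyama–Michael addition then closure), the diene CH2 bonding to the heptyl-bearing β-carbon (C2–C3 of ring A) and the ketene-acetal carbon to the α-carbon (C1–C6). Ring A thereby closes as a six-membered carbocycle by intermolecular [4+2] annulation, first as the 1,4-cyclohexadiene 13, which aromatises by 1,4-elimination of methanol from its mixed ketal to the aryl silyl ether 14, and dilute acid then frees the C6 phenol. The closest known reaction type is the cycloaddition–aromatisation of 1-alkoxy-1-silyloxy-3-oxygenated butadienes with alk-2-ynoic esters, which gives 6-alkyl-2-hydroxy-4-alkoxybenzoates. The only new stereocentre, the ketal carbon of 13, forms as a racemate without control and is erased on aromatisation. The step needs a single regiochemistry, and matched polarisation secures it: both donor oxygens raise the HOMO coefficient at the CH2 terminus, while the ester makes the alkyne β-carbon the electrophilic end. The aryl ester lowers the LUMO relative to an alkyl ynoate, and because the ketal loses its methoxy group but keeps the silyloxy oxygen, the C6 hydroxyl and C4 methoxy emerge already differentiated.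

Step 7
Reactants: 15 tert-butyl 4-[(2-heptyl-6-hydroxy-4-methoxybenzoyl)oxy]-2-methoxy-6-pentylbenzoate
Product: 16 4-[(2-heptyl-6-hydroxy-4-methoxybenzoyl)oxy]-2-methoxy-6-pentylbenzoic acid (target)
Conditions: TFA–CH2Cl2 (1:4), Et3SiH (3 equiv), 0 °C → rt
Reagents that add atoms: none
Why: Acidolysis of the tert-butyl ester (alkyl–oxygen cleavage through the tert-butyl cation) should leave the aryl depside ester, both methyl ethers and the phenol untouched, while the silane reduces the cation to isobutane before it can alkylate the electron-rich ring A.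

**Compound list**

1 | 2-methoxy-6-methylbenzoic acid | Cc1cccc(OC)c1C(=O)O | starting material
2 | tert-butyl 2-methoxy-6-methylbenzoate | Cc1cccc(OC)c1C(=O)OC(C)(C)C | intermediate
3 | 1-iodobutane | CCCCI | starting material
4 | tert-butyl 2-(lithiomethyl)-6-methoxybenzoate (benzylic lithium species, not isolated) | [Li]Cc1cccc(OC)c1C(=O)OC(C)(C)C | intermediate
5 | tert-butyl 2-methoxy-6-pentylbenzoate | CCCCCc1cccc(OC)c1C(=O)OC(C)(C)C | intermediate
6 | tert-butyl 2-methoxy-6-pentyl-4-(4,4,5,5-tetramethyl-1,3,2-dioxaborolan-2-yl)benzoate (aryl pinacol boronate, not isolated) | CCCCCc1cc(B2OC(C)(C)C(C)(C)O2)cc(OC)c1C(=O)OC(C)(C)C | intermediate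
7 | tert-butyl 4-hydroxy-2-methoxy-6-pentylbenzoate | CCCCCc1cc(O)cc(OC)c1C(=O)OC(C)(C)C | intermediate
8 | dec-2-ynoic acid | CCCCCCCC#CC(=O)O | starting material
9 | tert-butyl 4-(dec-2-ynoyloxy)-2-methoxy-6-pentylbenzoate | CCCCCCCC#CC(=O)Oc1cc(CCCCC)c(C(=O)OC(C)(C)C)c(OC)c1 | intermediate
10 | methyl (E)-3-methoxybut-2-enoate | CO/C(C)=C/C(=O)OC | starting material
11 | lithium 1,3-dimethoxybuta-1,3-dien-1-olate (lithium dienolate, not isolated) | C=C(OC)C=C(OC)O[Li] | intermediate
12 | 1,3-dimethoxy-1-(trimethylsilyloxy)buta-1,3-diene (ketene-acetal geometry undefined, used as formed) | C=C(OC)C=C(OC)O[Si](C)(C)C | intermediate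
13 | tert-butyl 4-{[2-heptyl-4,6-dimethoxy-6-(trimethylsilyloxy)cyclohexa-1,4-diene-1-carbonyl]oxy}-2-methoxy-6-pentylbenzoate (racemic at the ketal carbon, not isolated) | CCCCCCCC1=C(C(=O)Oc2cc(CCCCC)c(C(=O)OC(C)(C)C)c(OC)c2)C(OC)(O[Si](C)(C)C)C=C(OC)C1 | intermediate
14 | tert-butyl 4-{[2-heptyl-4-methoxy-6-(trimethylsilyloxy)benzoyl]oxy}-2-methoxy-6-pentylbenzoate (not isolated) | CCCCCCCc1cc(OC)cc(O[Si](C)(C)C)c1C(=O)Oc1cc(CCCCC)c(C(=O)OC(C)(C)C)c(OC)c1 | intermediate
15 | tert-butyl 4-[(2-heptyl-6-hydroxy-4-methoxybenzoyl)oxy]-2-methoxy-6-pentylbenzoate | CCCCCCCc1cc(OC)cc(O)c1C(=O)Oc1cc(CCCCC)c(C(=O)OC(C)(C)C)c(OC)c1 | intermediate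
16 | 4-[(2-heptyl-6-hydroxy-4-methoxybenzoyl)oxy]-2-methoxy-6-pentylbenzoic acid (CNP0341430.0) | CCCCCCCc1cc(OC)cc(O)c1C(=O)Oc1cc(CCCCC)c(C(=O)O)c(OC)c1 | target

**Step count**

Total: 7 steps. Longest linear sequence: 6 steps (steps 1, 2, 3, 4, 6, 7 from compound 1); the diene is made separately in one step (step 5).

**Steps most likely to fail**

Step 6. The internal alkyne may add too slowly, so that the diene is lost first to silyl migration or adventitious hydrolysis. The silyl ketene acetal may also attack the activated aryl ester carbonyl (acyl transfer releasing the ring-B phenol), or stop at the open-chain Michael stage. The fallback runs the same cycloaddition on an ordinary alkyl ynoate and makes the depside bond afterwards. It sets out from 8, which is esterified with benzyl alcohol (DCC, cat. DMAP) to benzyl dec-2-ynoate F1. Heating F1 with diene 12 should give the cycloadduct benzyl 2-heptyl-4,6-dimethoxy-6-(trimethylsilyloxy)cyclohexa-1,4-diene-1-carboxylate F2. This loses methanol to benzyl 2-heptyl-4-methoxy-6-(trimethylsilyloxy)benzoate F3, and dilute acid desilylates it to benzyl 2-heptyl-6-hydroxy-4-methoxybenzoate F4. Hydrogenolysis (H2, Pd/C, EtOAc) would give 2-heptyl-6-hydroxy-4-methoxybenzoic acid F5. Carbodiimide condensation of F5 with phenol 7 (DCC, toluene, rt) comes back to the route at 15.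

Step 2. The lithiated toluate may add to the ester of unreacted 2 (self-condensation), or the product may be deprotonated and butylated a second time. The fallback uses the carboxylate itself as the activating group. It sets out from 1, which with two equivalents of LDA (THF, −78 °C) should form the dilithio species lithium 2-(lithiomethyl)-6-methoxybenzoate F6. Alkylation with 3 and acidification would give 2-methoxy-6-pentylbenzoic acid F7. Esterification with tert-butyl trichloroacetimidate as in step 1 comes back to the route at 5.

Step 4. The carbodiimide-activated ynoate may suffer conjugate addition of DMAP or of the phenol, base-induced isomerisation to the allenoate, or rearrangement to the N-acylurea. The fallback acylates without a nucleophilic catalyst. It sets out from 8, which oxalyl chloride and catalytic DMF (CH2Cl2, 0 °C) would convert into dec-2-ynoyl chloride F8. Reaction of F8 with phenol 7 and 2,6-lutidine (CH2Cl2, −20 °C) comes back to the route at 9.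

**Further compounds**

F1 | step 6 | benzyl dec-2-ynoate | CCCCCCCC#CC(=O)OCc1ccccc1
F2 | step 6 | benzyl 2-heptyl-4,6-dimethoxy-6-(trimethylsilyloxy)cyclohexa-1,4-diene-1-carboxylate (racemic) | CCCCCCCC1=C(C(=O)OCc2ccccc2)C(OC)(O[Si](C)(C)C)C=C(OC)C1
F3 | step 6 | benzyl 2-heptyl-4-methoxy-6-(trimethylsilyloxy)benzoate | CCCCCCCc1cc(OC)cc(O[Si](C)(C)C)c1C(=O)OCc1ccccc1
F4 | step 6 | benzyl 2-heptyl-6-hydroxy-4-methoxybenzoate | CCCCCCCc1cc(OC)cc(O)c1C(=O)OCc1ccccc1
F5 | step 6 | 2-heptyl-6-hydroxy-4-methoxybenzoic acid | CCCCCCCc1cc(OC)cc(O)c1C(=O)O
F6 | step 2 | lithium 2-(lithiomethyl)-6-methoxybenzoate | [Li]Cc1cccc(OC)c1C(=O)O[Li]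
F7 | step 2 | 2-methoxy-6-pentylbenzoic acid | CCCCCc1cccc(OC)c1C(=O)O
F8 | step 4 | dec-2-ynoyl chloride | CCCCCCCC#CC(=O)Cl
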